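**Plan**

- Retrosynthesis: the C14=C15′ enal bond is cut first (directed aldol condensation) into the trans aldehyde, taken from imbricatolic acid, and the 5-epi cis aldehyde. In the cis half the C9′–C11′ bond (side chain), the C8′–C17′ bond (exo-methylene) and then the C4′–C5′ bond of ring A are cut, leaving a 4-methyl-4-alkylcyclohexadienone from a Robinson annulation.
- Enabling feature of the cis half: C10′ with its methyl is the quaternary carbon of ring B, so ring B can be a prochiral 4,4-disubstituted cyclohexadienone. C4′ is the α-carbon of the C19′ carbonyl, so C4′–C5′ is a Michael bond from a C19′ aldehyde enamine to one enone arm, and the other arm remains as the C7′ ketone with C8′=C9′.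
- Forward: ring B is built first, ring A is closed by the amine-catalysed desymmetrizing Michael addition, C19′ is oxidised and protected, the chain is added at C9′, C17′ is installed and C7′ deoxygenated. The halves are then joined by the aldol condensation and deprotected.
- Stereochemistry: C4′, C5′ and C10′ come from the chiral amine catalyst in the key step, C9′ from convex-face conjugate addition, and C13′ from enzymatic desymmetrization of dimethyl 3-methylglutarate. The five stereocentres of the trans half come from imbricatolic acid, and the (E)-enal from thermodynamic control in the dehydration.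

Key step: step 6

Assumption: imbricatolic acid, (13S)-15-hydroxylabd-8(17)-en-19-oic acid, is taken as a purchasable chiral-pool diterpene acid; locants follow labdane numbering (primed in the plan for the cis half) and β is the face of the C10 methyl group.

**Route**

Step 1
Reactants: 1 dihydromyrcene (racemic 3,7-dimethylocta-1,6-diene)
Product: 3 (E)-2,6-dimethylocta-2,7-dienal, via allylic alcohol 2 (not isolated)
Conditions: SeO2 (cat.), t-BuOOH, CH2Cl2, rt; then MnO2, CH2Cl2, rt
Reagents that add atoms: tert-butyl hydroperoxide CC(C)(C)OO (oxygen, relayed by the SeO2 catalyst O=[Se]=O)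
Why: Selenium dioxide allylic oxidation (ene reaction then [2,3]-sigmatropic shift) attacks the (E)-methyl group of the electron-rich trisubstituted alkene in preference to the vinyl group, and MnO2 oxidation of the allylic alcohol completes the (E)-enal.

Step 2
Reactants: 3 (E)-2,6-dimethylocta-2,7-dienal
Product: 4 2,6-dimethyloct-7-enal (stereoisomer mixture)
Conditions: Pd(PPh3)4 (cat.), Bu3SnH, AcOH, THF, rt
Reagents that add atoms: none
Why: Palladium-catalysed conjugate reduction of an enal with tin hydride, followed by protonation of the tin enolate by AcOH, leaves the isolated vinyl group untouched; the new α-stereocentre forms as a racemate, which is harmless because it becomes the prochiral C10.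

Step 3
Reactants: 4 2,6-dimethyloct-7-enal; 5 methyl vinyl ketone
Product: 7 4-methyl-4-(4-methylhex-5-en-1-yl)cyclohex-2-en-1-one, via Michael adduct 6 (not isolated)
Conditions: KOH (cat.), EtOH, 0 °C to reflux
Reagents that add atoms: none
Why: Robinson annulation: hydroxide-mediated Michael addition of the α-branched aldehyde to methyl vinyl ketone gives keto aldehyde 6, whose intramolecular aldol condensation closes ring B; the quaternary carbon forms without control and is symmetrised in step 4.

Step 4
Reactants: 7 4-methyl-4-(4-methylhex-5-en-1-yl)cyclohex-2-en-1-one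
Product: 8 4-methyl-4-(4-methylhex-5-en-1-yl)cyclohexa-2,5-dien-1-one
Conditions: DDQ, 1,4-dioxane, reflux
Reagents that add atoms: none
Why: Quinone dehydrogenation of a 4,4-disubstituted cyclohexenone gives the cross-conjugated dienone, which cannot aromatise, and makes the ring carbon (future C10) prochiral.

Step 5
Reactants: 8 4-methyl-4-(4-methylhex-5-en-1-yl)cyclohexa-2,5-dien-1-one
Product: 9 2-methyl-5-(1-methyl-4-oxocyclohexa-2,5-dien-1-yl)pentanal (racemic)
Conditions: OsO4 (cat.), NaIO4, 2,6-lutidine, dioxane/H2O, rt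
Reagents that add atoms: sodium periodate [Na+].[O-]I(=O)(=O)=O (oxygen, relayed by the OsO4 catalyst O=[Os](=O)(=O)=O)
Why: Lemieux–Johnson cleavage: OsO4 dihydroxylates the isolated vinyl group far faster than the electron-poor dienone double bonds and periodate cleaves the diol to the α-methyl aldehyde, whose configuration is irrelevant because C4 is planarised in the enamine.

Step 6
Reactants: 9 2-methyl-5-(1-methyl-4-oxocyclohexa-2,5-dien-1-yl)pentanal
Product: 10 7-oxo-11,12,13,14,15,16,17-heptanor-5β-labd-8-en-19-al (cis-fused; C19 aldehyde β; H5 β; C10 methyl β)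
Conditions: 1-[(1R,2R)-2-aminocyclohexyl]-3-[3,5-bis(trifluoromethyl)phenyl]thiourea (20 mol %), PhCO2H (20 mol %), toluene, rt
Reagents that add atoms: none
Why: Proposed new method: the primary amine condenses with the C19 aldehyde of 9 to a trisubstituted enamine, whose C4 adds to C5 of one enone arm while the thiourea hydrogen-bonds the dienone carbonyl, and hydrolysis of the resulting imine returns the catalyst; the closest known reaction type is the secondary-amine-catalysed desymmetrizing intramolecular Michael addition of unbranched aldehydes to 4,4-disubstituted cyclohexadienones, combined with the primary-amine–thiourea enamine additions of α-branched aldehydes to nitroalkenes that create quaternary carbons. Ring A closes in the 6-exo-trig mode. C10 and C5 are set together by the catalyst, which selects one of the two enantiotopic enone arms (the catalyst antipode is chosen to match the arm required), and the three-carbon tether from C10 can reach C5 only on its own face, so H5 must end cis to the C10 methyl. C4 is set by the orientation of the enamine in the chair-like transition state: the C19 arm carrying the bulky catalyst is expected to sit on the convex side away from ring B, which places C19 cis to H5 and the C18 methyl under ring B. The step needs arm selectivity, this C4 orientation and mono-addition; mono-addition is secured by the substrate because the second enone arm cannot be reached once ring A is closed and survives as the C7 ketone with the C8=C9 double bond.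

Step 7
Reactants: 10 7-oxo-11,12,13,14,15,16,17-heptanor-5β-labd-8-en-19-al
Product: 11 7-oxo-11,12,13,14,15,16,17-heptanor-5β-labd-8-en-19-oic acid
Conditions: NaClO2, NaH2PO4, 2-methyl-2-butene, t-BuOH/H2O, rt
Reagents that add atoms: sodium chlorite [Na+].[O-]Cl=O
Why: Pinnick oxidation converts the neopentyl aldehyde into the acid without touching the enone, and the quaternary C4 cannot epimerise.

Step 8
Reactants: 11 7-oxo-11,12,13,14,15,16,17-heptanor-5β-labd-8-en-19-oic acid
Product: 12 2-(trimethylsilyl)ethyl 7-oxo-11,12,13,14,15,16,17-heptanor-5β-labd-8-en-19-oate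
Conditions: Me3SiCH2CH2OH, PPh3, DIAD, THF, 0 °C to rt
Reagents that add atoms: 2-(trimethylsilyl)ethanol C[Si](C)(C)CCO
Why: Mitsunobu esterification activates the alcohol as its oxyphosphonium salt, so the hindered tertiary carboxylate only has to attack a primary carbon; no stereocentre is touched.

Step 9
Reactants: 13 dimethyl 3-methylglutarate
Product: 14 (R)-5-methoxy-3-methyl-5-oxopentanoic acid
Conditions: pig liver esterase, pH 7 phosphate buffer/MeOH, −10 °C
Reagents that add atoms: water O
Why: Enzymatic desymmetrization: the esterase is expected to hydrolyse the pro-S ester group of the prochiral diester and so give the (R)-half-ester, which fixes the future C13 stereocentre of the cis half.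

Step 10
Reactants: 14 (R)-5-methoxy-3-methyl-5-oxopentanoic acid
Product: 15 methyl (R)-5-hydroxy-3-methylpentanoate
Conditions: BH3·SMe2, THF, −10 °C to rt; MeOH quench
Reagents that add atoms: none
Why: Borane reduces the free carboxylic acid through an acyloxyborane much faster than the methyl ester, so the acid terminus becomes the future C15 alcohol and the stereocentre is untouched.

Step 11
Reactants: 15 methyl (R)-5-hydroxy-3-methylpentanoate
Product: 16 methyl (R)-5-(tert-butyldimethylsilyloxy)-3-methylpentanoate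
Conditions: TBSCl, imidazole, DMF, rt
Reagents that add atoms: tert-butyldimethylsilyl chloride CC(C)(C)[Si](C)(C)Cl
Why: Silylation of the primary alcohol prevents lactonisation and carries the C15 oxygen through the organometallic steps.

Step 12
Reactants: 16 methyl (R)-5-(tert-butyldimethylsilyloxy)-3-methylpentanoate
Product: 17 (S)-5-(tert-butyldimethylsilyloxy)-3-methylpentan-1-ol
Conditions: LiAlH4, Et2O, 0 °C
Reagents that add atoms: none
Why: Hydride reduction of the ester gives the primary alcohol (future C11) while the silyl ether is stable at 0 °C; the descriptor changes only through the priority rules.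

Step 13
Reactants: 17 (S)-5-(tert-butyldimethylsilyloxy)-3-methylpentan-1-ol
Product: 18 (R)-(5-bromo-3-methylpentyloxy)(tert-butyl)dimethylsilane
Conditions: CBr4, PPh3, CH2Cl2, 0 °C
Reagents that add atoms: carbon tetrabromide BrC(Br)(Br)Br
Why: Appel bromination converts the primary alcohol into the bromide under neutral conditions that leave the silyl ether intact.

Step 14
Reactants: 12 2-(trimethylsilyl)ethyl 7-oxo-11,12,13,14,15,16,17-heptanor-5β-labd-8-en-19-oate; 18 (R)-(5-bromo-3-methylpentyloxy)(tert-butyl)dimethylsilane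
Product: 20 2-(trimethylsilyl)ethyl (13S)-15-(tert-butyldimethylsilyloxy)-7-(trimethylsilyloxy)-17-nor-5β-labd-7-en-19-oate, via Grignard reagent 19 (not isolated)
Conditions: 18, Mg, THF; then CuBr·SMe2 (10 mol %), Me3SiCl, HMPA, THF, −78 °C, 12; Et3N, pentane work-up
Reagents that add atoms: chlorotrimethylsilane C[Si](C)(C)Cl
Why: Copper-catalysed conjugate addition of the Grignard reagent with Me3SiCl trapping should deliver the chain to C9 by axial attack anti to the pseudoaxial C1 of ring A, that is on the convex β face of the cis-fused bicycle, cis to the C10 methyl and H5.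

Step 15
Reactants: 20 2-(trimethylsilyl)ethyl (13S)-15-(tert-butyldimethylsilyloxy)-7-(trimethylsilyloxy)-17-nor-5β-labd-7-en-19-oate
Product: 23 2-(trimethylsilyl)ethyl (13S)-15-(tert-butyldimethylsilyloxy)-7-oxo-5β-labd-8(17)-en-19-oate, via Mannich base 21 (not isolated), via methiodide 22 (not isolated)
Conditions: CH2=NMe2+ I−, CH2Cl2, rt; MeI; aq. NaHCO3, CH2Cl2, rt
Reagents that add atoms: dimethyl(methylene)ammonium iodide C=[N+](C)C.[I-]
Why: Regiospecific Mannich reaction of the silyl enol ether at C8, N-methylation and base-induced elimination of trimethylamine give the α-methylene ketone; C8 becomes sp2 and the C9 centre is not acidic enough to epimerise under bicarbonate.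

Step 16
Reactants: 23 2-(trimethylsilyl)ethyl (13S)-15-(tert-butyldimethylsilyloxy)-7-oxo-5β-labd-8(17)-en-19-oate
Product: 24 2-(trimethylsilyl)ethyl (13S)-15-(tert-butyldimethylsilyloxy)-7-hydroxy-5β-labd-8(17)-en-19-oate (C7 epimers)
Conditions: NaBH4, CeCl3·7H2O, MeOH, −78 °C
Reagents that add atoms: none
Why: Luche reduction delivers hydride 1,2 to the α-methylene ketone; the C7 configuration is immaterial because C7 becomes CH2 in step 18.

Step 17
Reactants: 24 2-(trimethylsilyl)ethyl (13S)-15-(tert-butyldimethylsilyloxy)-7-hydroxy-5β-labd-8(17)-en-19-oate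
Product: 25 2-(trimethylsilyl)ethyl (13S)-15-(tert-butyldimethylsilyloxy)-7-formyloxy-5β-labd-8(17)-en-19-oate
Conditions: HCO2Ac, pyridine, CH2Cl2, 0 °C
Reagents that add atoms: acetic formic anhydride CC(=O)OC=O
Why: Acylation of the secondary allylic alcohol with the mixed anhydride transfers the more electrophilic formyl group and installs both leaving group and hydride source for the next step.

Step 18
Reactants: 25 2-(trimethylsilyl)ethyl (13S)-15-(tert-butyldimethylsilyloxy)-7-formyloxy-5β-labd-8(17)-en-19-oate
Product: 26 2-(trimethylsilyl)ethyl (13S)-15-(tert-butyldimethylsilyloxy)-5β-labd-8(17)-en-19-oate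
Conditions: Pd(OAc)2 (5 mol %), PBu3, THF, 40 °C
Reagents that add atoms: none
Why: Palladium-catalysed hydrogenolysis of an allylic formate: ionisation gives a π-allyl palladium formate, loss of CO2 a palladium hydride, and hydride transfer to the more substituted terminus C7 leaves the exocyclic C8=C17 double bond; C9 is not part of the allyl unit and keeps its configuration.

Step 19
Reactants: 26 2-(trimethylsilyl)ethyl (13S)-15-(tert-butyldimethylsilyloxy)-5β-labd-8(17)-en-19-oate
Product: 27 2-(trimethylsilyl)ethyl (13S)-15-hydroxy-5β-labd-8(17)-en-19-oate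
Conditions: camphorsulfonic acid (cat.), MeOH/CH2Cl2, 0 °C
Reagents that add atoms: none
Why: Acid-catalysed methanolysis removes the primary silyl ether, while the 2-(trimethylsilyl)ethyl ester and the exocyclic alkene tolerate the mild acid.

Step 20
Reactants: 27 2-(trimethylsilyl)ethyl (13S)-15-hydroxy-5β-labd-8(17)-en-19-oate
Product: 28 2-(trimethylsilyl)ethyl (13S)-15-oxo-5β-labd-8(17)-en-19-oate
Conditions: Dess–Martin periodinane, pyridine, CH2Cl2, rt
Reagents that add atoms: none
Why: Dess–Martin oxidation gives the aldehyde without over-oxidation, and C13 lies β to the new carbonyl and cannot epimerise.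

Step 21
Reactants: 29 imbricatolic acid, (13S)-15-hydroxylabd-8(17)-en-19-oic acid
Product: 30 (13S)-15-oxolabd-8(17)-en-19-oic acid
Conditions: Dess–Martin periodinane, CH2Cl2, rt
Reagents that add atoms: none
Why: Dess–Martin oxidation of the primary alcohol proceeds in the presence of the hindered tertiary carboxylic acid and the exocyclic alkene.

Step 22
Reactants: 30 (13S)-15-oxolabd-8(17)-en-19-oic acid
Product: 31 2-(trimethylsilyl)ethyl (13S)-15-oxolabd-8(17)-en-19-oate
Conditions: Me3SiCH2CH2OH, PPh3, DIAD, THF, 0 °C to rt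
Reagents that add atoms: 2-(trimethylsilyl)ethanol C[Si](C)(C)CCO
Why: Mitsunobu esterification works at the alcohol carbon and so overcomes the hindrance of the axial C19 acid, and it is done after the oxidation so that no free hydroxyl competes.

Step 23
Reactants: 31 2-(trimethylsilyl)ethyl (13S)-15-oxolabd-8(17)-en-19-oate
Product: 32 2-(trimethylsilyl)ethyl (13S)-15-(cyclohexylimino)labd-8(17)-en-19-oate
Conditions: cyclohexylamine, 4 Å molecular sieves, Et2O, rt
Reagents that add atoms: cyclohexylamine NC1CCCCC1
Why: Imine condensation under dehydrating conditions turns the trans aldehyde into the donor for a directed aldol reaction.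

Step 24
Reactants: 32 2-(trimethylsilyl)ethyl (13S)-15-(cyclohexylimino)labd-8(17)-en-19-oate; 28 2-(trimethylsilyl)ethyl (13S)-15-oxo-5β-labd-8(17)-en-19-oate
Product: 35 bis[2-(trimethylsilyl)ethyl] ester of the target, via lithium aza-enolate 33 (not isolated), via hydroxy imine 34 (not isolated)
Conditions: LiN(i-Pr)2, THF, −78 to 0 °C; 28, −78 °C; aq. oxalic acid, THF, rt to 40 °C
Reagents that add atoms: water O
Why: Directed aldol condensation: the aza-enolate of the imine fixes the donor role of the trans half, adds to aldehyde 28, and acidic hydrolysis with dehydration gives the conjugated enal in its thermodynamically favoured (E) geometry (CHO trans to C14 of the cis half); neither C13 centre is an acidic position.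

Step 25
Reactants: 35 bis[2-(trimethylsilyl)ethyl] ester of the target
Product: 36 CNP0229303.1 (target)
Conditions: Bu4NF, THF, 0 °C to rt; dilute aq. HCl work-up
Reagents that add atoms: none
Why: Fluoride attacks silicon and each ester fragments to carboxylate, ethylene and Me3SiF, a cleavage at the alkyl side that does not depend on the hindrance at C4 and leaves the enal and both exocyclic alkenes untouched.

**Compound list**

1 | dihydromyrcene (racemic 3,7-dimethylocta-1,6-diene) | C=CC(C)CCC=C(C)C | starting material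
2 | (E)-2,6-dimethylocta-2,7-dien-1-ol (not isolated) | OC/C(C)=C/CCC(C)C=C | intermediate
3 | (E)-2,6-dimethylocta-2,7-dienal | O=C/C(C)=C/CCC(C)C=C | intermediate
4 | 2,6-dimethyloct-7-enal | O=CC(C)CCCC(C)C=C | intermediate
5 | methyl vinyl ketone | CC(=O)C=C | starting material
6 | 2,6-dimethyl-2-(3-oxobutyl)oct-7-enal (not isolated) | CC(=O)CCC(C)(C=O)CCCC(C)C=C | intermediate
7 | 4-methyl-4-(4-methylhex-5-en-1-yl)cyclohex-2-en-1-one | C=CC(C)CCCC1(C)CCC(=O)C=C1 | intermediate
8 | 4-methyl-4-(4-methylhex-5-en-1-yl)cyclohexa-2,5-dien-1-one | C=CC(C)CCCC1(C)C=CC(=O)C=C1 | intermediate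
9 | 2-methyl-5-(1-methyl-4-oxocyclohexa-2,5-dien-1-yl)pentanal | CC(C=O)CCCC1(C)C=CC(=O)C=C1 | intermediate
10 | 7-oxo-11,12,13,14,15,16,17-heptanor-5β-labd-8-en-19-al | O=C1C=C[C@@]2(C)CCC[C@](C)(C=O)[C@H]2C1 | intermediate
11 | 7-oxo-11,12,13,14,15,16,17-heptanor-5β-labd-8-en-19-oic acid | O=C1C=C[C@@]2(C)CCC[C@](C)(C(=O)O)[C@H]2C1 | intermediate
12 | 2-(trimethylsilyl)ethyl 7-oxo-11,12,13,14,15,16,17-heptanor-5β-labd-8-en-19-oate | O=C1C=C[C@@]2(C)CCC[C@](C)(C(=O)OCC[Si](C)(C)C)[C@H]2C1 | intermediate
13 | dimethyl 3-methylglutarate | COC(=O)CC(C)CC(=O)OC | starting material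
14 | (R)-5-methoxy-3-methyl-5-oxopentanoic acid | OC(=O)C[C@@H](C)CC(=O)OC | intermediate
15 | methyl (R)-5-hydroxy-3-methylpentanoate | OCC[C@@H](C)CC(=O)OC | intermediate
16 | methyl (R)-5-(tert-butyldimethylsilyloxy)-3-methylpentanoate | CC(C)(C)[Si](C)(C)OCC[C@@H](C)CC(=O)OC | intermediate
17 | (S)-5-(tert-butyldimethylsilyloxy)-3-methylpentan-1-ol | CC(C)(C)[Si](C)(C)OCC[C@@H](C)CCO | intermediate
18 | (R)-(5-bromo-3-methylpentyloxy)(tert-butyl)dimethylsilane | CC(C)(C)[Si](C)(C)OCC[C@@H](C)CCBr | intermediate
19 | (R)-[5-(tert-butyldimethylsilyloxy)-3-methylpentyl]magnesium bromide (not isolated) | Br[Mg]CC[C@H](C)CCO[Si](C)(C)C(C)(C)C | intermediate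
20 | 2-(trimethylsilyl)ethyl (13S)-15-(tert-butyldimethylsilyloxy)-7-(trimethylsilyloxy)-17-nor-5β-labd-7-en-19-oate | CC(C)(C)[Si](C)(C)OCC[C@@H](C)CC[C@H]1C=C(O[Si](C)(C)C)C[C@H]2[C@]1(C)CCC[C@]2(C)C(=O)OCC[Si](C)(C)C | intermediate
21 | 2-(trimethylsilyl)ethyl (13S)-15-(tert-butyldimethylsilyloxy)-17-(dimethylamino)-7-oxo-5β-labdan-19-oate, C8 epimers (not isolated) | CC(C)(C)[Si](C)(C)OCC[C@@H](C)CC[C@H]1C(CN(C)C)C(=O)C[C@H]2[C@]1(C)CCC[C@]2(C)C(=O)OCC[Si](C)(C)C | intermediate
22 | N-methyl ammonium iodide of 21 (not isolated) | CC(C)(C)[Si](C)(C)OCC[C@@H](C)CC[C@H]1C(C[N+](C)(C)C)C(=O)C[C@H]2[C@]1(C)CCC[C@]2(C)C(=O)OCC[Si](C)(C)C.[I-] | intermediate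
23 | 2-(trimethylsilyl)ethyl (13S)-15-(tert-butyldimethylsilyloxy)-7-oxo-5β-labd-8(17)-en-19-oate | CC(C)(C)[Si](C)(C)OCC[C@@H](C)CC[C@H]1C(=C)C(=O)C[C@H]2[C@]1(C)CCC[C@]2(C)C(=O)OCC[Si](C)(C)C | intermediate
24 | 2-(trimethylsilyl)ethyl (13S)-15-(tert-butyldimethylsilyloxy)-7-hydroxy-5β-labd-8(17)-en-19-oate, C7 epimers | CC(C)(C)[Si](C)(C)OCC[C@@H](C)CC[C@H]1C(=C)C(O)C[C@H]2[C@]1(C)CCC[C@]2(C)C(=O)OCC[Si](C)(C)C | intermediate
25 | 2-(trimethylsilyl)ethyl (13S)-15-(tert-butyldimethylsilyloxy)-7-formyloxy-5β-labd-8(17)-en-19-oate, C7 epimers | CC(C)(C)[Si](C)(C)OCC[C@@H](C)CC[C@H]1C(=C)C(OC=O)C[C@H]2[C@]1(C)CCC[C@]2(C)C(=O)OCC[Si](C)(C)C | intermediate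
26 | 2-(trimethylsilyl)ethyl (13S)-15-(tert-butyldimethylsilyloxy)-5β-labd-8(17)-en-19-oate | CC(C)(C)[Si](C)(C)OCC[C@@H](C)CC[C@H]1C(=C)CC[C@H]2[C@]1(C)CCC[C@]2(C)C(=O)OCC[Si](C)(C)C | intermediate
27 | 2-(trimethylsilyl)ethyl (13S)-15-hydroxy-5β-labd-8(17)-en-19-oate | OCC[C@@H](C)CC[C@H]1C(=C)CC[C@H]2[C@]1(C)CCC[C@]2(C)C(=O)OCC[Si](C)(C)C | intermediate
28 | 2-(trimethylsilyl)ethyl (13S)-15-oxo-5β-labd-8(17)-en-19-oate | O=CC[C@@H](C)CC[C@H]1C(=C)CC[C@H]2[C@]1(C)CCC[C@]2(C)C(=O)OCC[Si](C)(C)C | intermediate
29 | imbricatolic acid, (13S)-15-hydroxylabd-8(17)-en-19-oic acid | C=C1CC[C@@H]2[C@](C)(CCC[C@]2(C)C(=O)O)[C@H]1CC[C@H](C)CCO | starting material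
30 | (13S)-15-oxolabd-8(17)-en-19-oic acid | C=C1CC[C@@H]2[C@](C)(CCC[C@]2(C)C(=O)O)[C@H]1CC[C@H](C)CC=O | intermediate
31 | 2-(trimethylsilyl)ethyl (13S)-15-oxolabd-8(17)-en-19-oate | C=C1CC[C@@H]2[C@](C)(CCC[C@]2(C)C(=O)OCC[Si](C)(C)C)[C@H]1CC[C@H](C)CC=O | intermediate
32 | 2-(trimethylsilyl)ethyl (13S)-15-(cyclohexylimino)labd-8(17)-en-19-oate | C=C1CC[C@@H]2[C@](C)(CCC[C@]2(C)C(=O)OCC[Si](C)(C)C)[C@H]1CC[C@H](C)CC=NC1CCCCC1 | intermediate
33 | lithium aza-enolate of 32 (not isolated) | C=C1CC[C@@H]2[C@](C)(CCC[C@]2(C)C(=O)OCC[Si](C)(C)C)[C@H]1CC[C@H](C)C=CN([Li])C1CCCCC1 | intermediate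
34 | aldol adduct, β-hydroxy imine, diastereomer mixture (not isolated) | C=C1CC[C@@H]2[C@](C)(CCC[C@]2(C)C(=O)OCC[Si](C)(C)C)[C@H]1CC[C@H](C)C(C=NC3CCCCC3)C(O)C[C@@H](C)CC[C@H]1C(=C)CC[C@H]2[C@]1(C)CCC[C@]2(C)C(=O)OCC[Si](C)(C)C | intermediate
35 | bis[2-(trimethylsilyl)ethyl] ester of the target | C=C1CC[C@@H]2[C@](C)(CCC[C@]2(C)C(=O)OCC[Si](C)(C)C)[C@H]1CC[C@H](C)/C(C=O)=C\C[C@@H](C)CC[C@H]1C(=C)CC[C@H]2[C@]1(C)CCC[C@]2(C)C(=O)OCC[Si](C)(C)C | intermediate
36 | CNP0229303.1 | C=C1CC[C@@H]2[C@](C)(CCC[C@]2(C)C(=O)O)[C@H]1CC[C@H](C)/C(C=O)=C\C[C@@H](C)CC[C@H]1C(=C)CC[C@H]2[C@]1(C)CCC[C@]2(C)C(=O)O | target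

**Step count and risks**

Total: 25 steps. Longest linear sequence: 17 steps (steps 1–8, 14–20, 24, 25).

Steps most likely to fail:

1. Step 6. The hindered trisubstituted enamine may add too slowly, or the catalyst may discriminate poorly between the two enone arms or between the two orientations at C4. The fallback uses known enolate chemistry and sets out from 9. Pinnick oxidation gives 2-methyl-5-(1-methyl-4-oxocyclohexa-2,5-dien-1-yl)pentanoic acid F1, and Steglich esterification with (S)-1-phenylethanol (DCC, DMAP) gives the (S)-1-phenylethyl ester F2. KN(SiMe3)2 in THF at −78 °C forms the ester enolate, which closes ring A by base-mediated intramolecular Michael addition to the dienone. The cyclised esters are diastereomers because of the phenylethyl group, and the one with the required core, (S)-1-phenylethyl 7-oxo-11,12,13,14,15,16,17-heptanor-5β-labd-8-en-19-oate F3, is separated by chromatography or crystallisation. Cleavage of the benzylic ester with TFA and Et3SiH returns to the route at acid 11.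

2. Step 14. The facial selectivity at C9 may be poor if the alternative ring conformer reacts, in which the copper reagent attacks the α face anti to an axial C10 methyl. The fallback sets out from 12 and turns that preference to advantage. The same addition then gives mainly the 9-epimeric silyl enol ether, 2-(trimethylsilyl)ethyl (13S)-15-(tert-butyldimethylsilyloxy)-7-(trimethylsilyloxy)-17-nor-5β,9β-labd-7-en-19-oate F4. Saegusa–Ito oxidation with Pd(OAc)2 in MeCN gives the C9-substituted enone, 2-(trimethylsilyl)ethyl (13S)-15-(tert-butyldimethylsilyloxy)-7-oxo-17-nor-5β-labd-8-en-19-oate F5. Conjugate reduction with [(Ph3P)CuH]6 and Me3SiCl should then deliver hydride to C9 from the face that the carbon nucleophile preferred, which puts the chain on the β face and returns to the route at silyl enol ether 20.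

3. Step 24. Proton transfer from the enolisable aldehyde 28 to the aza-enolate may compete with addition, and dehydration of the aldol may stall. The fallback replaces the basic donor by a Lewis-acid-mediated Mukaiyama aldol and sets out from 31. Me3SiOTf and Et3N give the silyl enol ether, 2-(trimethylsilyl)ethyl (13S)-15-(trimethylsilyloxy)labda-8(17),14-dien-19-oate F6. BF3·OEt2 in CH2Cl2 at −78 °C joins it to 28 to give the β-hydroxy aldehyde F7 (aldol adduct, diastereomer mixture). Mesylation (MsCl, Et3N) and elimination with DBU return to the route at 35.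

**Further compounds**

F1 | step 6 | 2-methyl-5-(1-methyl-4-oxocyclohexa-2,5-dien-1-yl)pentanoic acid | CC(CCCC1(C)C=CC(=O)C=C1)C(=O)O
F2 | step 6 | (S)-1-phenylethyl 2-methyl-5-(1-methyl-4-oxocyclohexa-2,5-dien-1-yl)pentanoate | CC(CCCC1(C)C=CC(=O)C=C1)C(=O)O[C@@H](C)c1ccccc1
F3 | step 6 | (S)-1-phenylethyl 7-oxo-11,12,13,14,15,16,17-heptanor-5β-labd-8-en-19-oate | O=C1C=C[C@@]2(C)CCC[C@](C)(C(=O)O[C@@H](C)c3ccccc3)[C@H]2C1
F4 | step 14 | 2-(trimethylsilyl)ethyl (13S)-15-(tert-butyldimethylsilyloxy)-7-(trimethylsilyloxy)-17-nor-5β,9β-labd-7-en-19-oate | CC(C)(C)[Si](C)(C)OCC[C@@H](C)CC[C@@H]1C=C(O[Si](C)(C)C)C[C@H]2[C@]1(C)CCC[C@]2(C)C(=O)OCC[Si](C)(C)C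
F5 | step 14 | 2-(trimethylsilyl)ethyl (13S)-15-(tert-butyldimethylsilyloxy)-7-oxo-17-nor-5β-labd-8-en-19-oate | CC(C)(C)[Si](C)(C)OCC[C@@H](C)CCC1=CC(=O)C[C@H]2[C@]1(C)CCC[C@]2(C)C(=O)OCC[Si](C)(C)C
F6 | step 24 | 2-(trimethylsilyl)ethyl (13S)-15-(trimethylsilyloxy)labda-8(17),14-dien-19-oate | C=C1CC[C@@H]2[C@](C)(CCC[C@]2(C)C(=O)OCC[Si](C)(C)C)[C@H]1CC[C@H](C)C=CO[Si](C)(C)C
F7 | step 24 | β-hydroxy aldehyde aldol adduct of 31 and 28, bis[2-(trimethylsilyl)ethyl] ester | C=C1CC[C@@H]2[C@](C)(CCC[C@]2(C)C(=O)OCC[Si](C)(C)C)[C@H]1CC[C@H](C)C(C=O)C(O)C[C@@H](C)CC[C@H]1C(=C)CC[C@H]2[C@]1(C)CCC[C@]2(C)C(=O)OCC[Si](C)(C)C
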